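(The readings are calculated with made-up constants.)

- elm: J 1.1 M; X 78 mM (held); run made earlier
- flask: J 2.3 M; X 78 mM (held); time 15 d

elm run (percent of the J charged)

| time / d | L / % | J / % |
|---|---|---|
| 0.625 | 12 | 57 |
| 1.25 | 25 | 30 |
| 2.08 | 30 | 13 |
| 4.00 | 28 | 2 |
| 6.00 | 26 | 1 |
| 10.0 | 23 | 0 |
| 20.0 | 21 | 0 |

(scatter of a reading: 1.5 percentage points)

Late in the elm run, at 10.0 d, J reads 0% and L reads 23%, less than the 30% read at 2.08 d, so the most L stands at a peak and not at the end.

- time, not beyond 15 d, at which the flask holds most L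
- the amount of L, in percent of the J charged, at that time

With X held, J in the elm run falls pseudo-first-order: its rate constant k, the share of J lost per unit time, reads 0.963 d⁻¹ up to 1.25 d and 0.975 d⁻¹ between 2.08 d and 4.00 d. The flask starts at 2.3 M of J, above the 1.1 M charged in the elm run, so the elm readings do not show k above that charge. The excursion time t_x, the time J takes at k to fall from the flask's charge to the elm charge, is 0.766 d. That is shorter than the 2.08 d of the elm peak reading, so this reckoning treats any change of k there as a correction and expects a peak near the elm reading.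

The forecast gives 2.6 d (1.7 d to 3.6 d) and 30% (25% to 33%), holding that “the percent-versus-time curve should not depend on the charge”.

The flask gives 29.8% at 2.68 d.

    J + E → Z (k = 0.550 M⁻¹ h⁻¹)
    E + Z → L (k = 0.890 M⁻¹ h⁻¹)
    E + L ⇌ G (K = 33.0 M⁻¹, k = 0.0140 M⁻¹ h⁻¹)
    L ⇌ Q (K = 2.80, k = 0.0580 h⁻¹)
    X ⇌ E, rate k5*(csat - [E]) (kL = 4.80 h⁻¹)

At 1.50 d, past t_x, the flask holds 29.2% of J, more than the 23.6% that k gives, and E, the dissolved reagent, stands at 0.0657 M against a saturation of 78 mM. For the neighbouring flask with 0.92 M of J, t_x comes out negative, −0.186 d, so its J starts below the elm charge. That neighbour reaches 30.6% of L, more than this flask's 29.8%, and holds 23.8% at 15.0 d.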